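**Retrosynthetic overview**
1. Cut the aryl–C(=O) bond. The target comes from its isomeric aryl ester by a light-driven O→C acyl shift (photo-Fries). The required carbon is the only unsubstituted ortho/para position on ring A.
2. Cut the ester C–O bond to give 2,4-diprenylresorcinol and (S)-4-hydroxyphenyllactic acid. The acid is used as its bis-O-TMS acid chloride, and the TMS groups fall off in the acylation work-up.
3. The (S)-hydroxy acid comes from L-tyrosine by NH2→OH exchange with retention. This is the only stereocentre, and it is bought.
4. Cut the two aryl–prenyl bonds to give resorcinol and prenol (ortho-directed double C-prenylation).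
5. No ring is built. Both benzene rings are purchased intact.

Assumption: CIP analysis of the given SMILES gives (S) at C-α, the same spatial arrangement as L-tyrosine. Every chemical transformation is counted as its own step, even where the product is carried forward crude.

**Route**

Step 1
Reactants: 1 L-tyrosine
Product: 2 (S)-2-hydroxy-3-(4-hydroxyphenyl)propanoic acid
Conditions: NaNO2 (slow addition), 1 M aq. H2SO4, 0 °C → rt; sulfamic acid quench; EtOAc extraction, recrystallise
Reagents that add atoms: water, O
Why: In this diazotisation–hydrolysis of an α-amino acid, the carboxylate expels N2 to form an α-lactone (inversion) and water opens it (second inversion), so net retention carries (S) into 2.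

Step 2
Reactants: 3 resorcinol; 4 prenol (3-methylbut-2-en-1-ol, 2.2 equiv in two portions)
Product: 5 2,4-bis(3-methylbut-2-en-1-yl)benzene-1,3-diol (2,4-diprenylresorcinol)
Conditions: acidic Al2O3 (Brockmann I, ~2 g/mmol), DCE, 80 °C; filter; SiO2 chromatography
Reagents that add atoms: prenol, CC(C)=CCO (two C5H9 units; water lost)
Why: In this alumina-templated Friedel–Crafts ortho-allylation, surface-bound phenoxide and surface-activated allylic alcohol deliver the primary terminus of the prenyl unit only to carbons ortho to oxygen, so C2 plus one of the equivalent C4/C6 positions gives 5 (stepwise 2,4-bis-allylation of 5-alkylresorcinols is known for this reaction type), the 4,6- and 2,4,6-products are removed by chromatography, and no stereocentre forms.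

Step 3
Reactants: 2 (S)-4-hydroxyphenyllactic acid
Product: 6 trimethylsilyl (S)-2-(trimethylsilyloxy)-3-[4-(trimethylsilyloxy)phenyl]propanoate
Conditions: HMDS (1.1 equiv), TMSCl (1.1 equiv), MeCN, rt → 50 °C, 2 h; filter NH4Cl under Ar; evaporate, strip with toluene; use crude
Reagents that add atoms: hexamethyldisilazane, C[Si](C)(C)N[Si](C)(C)C; chlorotrimethylsilane, C[Si](C)(C)Cl
Why: In this exhaustive O-silylation, one HMDS plus one TMSCl deliver exactly three Me3Si groups to the CO2H, α-OH and phenol OH with NH4Cl as the only by-product, and the near-neutral conditions do not touch C-α, so (S) is retained.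

Step 4
Reactants: 6 tris-TMS derivative
Product: 7 (S)-2-(trimethylsilyloxy)-3-[4-(trimethylsilyloxy)phenyl]propanoyl chloride
Conditions: (COCl)2 (1.05 equiv), DMF (2 mol %), CH2Cl2, 0 °C → rt, 2 h; evaporate; use crude at once
Reagents that add atoms: oxalyl chloride, O=C(Cl)C(=O)Cl
Why: In this silyl-ester-to-acid-chloride exchange (Vilsmeier-type activation), the silyl ester is converted to the acyl chloride with loss of TMSCl, CO and CO2, no HCl is released so both TMS ethers survive, and no base is present so C-α stays (S).

Step 5
Reactants: 7 acid chloride; 5 2,4-diprenylresorcinol (1.3 equiv, excess recovered)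
Product: 8 3-hydroxy-2,4-bis(3-methylbut-2-en-1-yl)phenyl (S)-2-hydroxy-3-(4-hydroxyphenyl)propanoate
Conditions: pyridine (1.5 equiv), CH2Cl2, −20 → 0 °C; then 10% aq. citric acid–THF, rt, 30 min; SiO2 chromatography
Reagents that add atoms: none (the work-up only replaces Me3Si by H)
Why: This pyridine-mediated O-acylation of a phenol favours the less hindered O1–H of 5 (one ortho prenyl rather than two), excess 5 suppresses bis-acylation, the weak base and low temperature avoid ketene formation so C-α stays (S), the two labile TMS ethers are hydrolysed in the mildly acidic work-up without touching the aryl ester or the prenyl groups, and the minor O3-acyl isomer is removed on silica.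

Step 6 (key step)
Reactants: 8 aryl ester
Product: 9 Lespeflorin C6, (S)-1-[2,4-dihydroxy-3,5-bis(3-methylbut-2-en-1-yl)phenyl]-2-hydroxy-3-(4-hydroxyphenyl)propan-1-one
Conditions: hν 254 nm (low-pressure Hg, FEP flow coil), Ar-degassed t-BuOH–MeCN 1:1, 0.01 M, 15 °C, tR ~30 min; neutral SiO2 chromatography (recover 5)
Reagents that add atoms: none
Why: Proposed new method: a protecting-group-free, stereoretentive photo-Fries migration of an enantiopure α-hydroxyacyl group onto a prenyl-blocked resorcinol. Singlet excitation homolyses the ArO–C(O) bond to a solvent-caged phenoxyl/acyl radical pair; the phenoxyl spin sites C2 and C4 carry prenyl groups, so attack there gives non-enolisable dienones that re-cleave, and productive recombination occurs only at C6–H (ortho shift); tautomerisation gives 9, whose chelated o-hydroxyaryl ketone deactivates by ESIPT and so resists the Norrish I cleavage typical of α-hydroxy aryl ketones. The spin sits on the acyl carbon and never on C-α, and cage recombination (≥10^9 s⁻¹) outruns decarbonylation (~10^6–10^7 s⁻¹), so (S) is retained. The viscous, H-bond-accepting, poor H-donor medium strengthens the cage, ties up the phenolic OH that could otherwise photocyclise onto a prenyl group, and traps any ketene from in-cage disproportionation so that racemic ester cannot re-form. The closest known reaction type is the photo-Fries rearrangement of simple achiral aryl alkanoates (for example resorcinol monoesters to 2,4-dihydroxyaryl ketones), which to my knowledge has not been shown for unprotected α-hydroxyacyl stereocentres or for prenyl-blocked resorcinols.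

**Compound list**
1 | L-tyrosine | N[C@@H](Cc1ccc(O)cc1)C(=O)O | starting material
2 | (S)-2-hydroxy-3-(4-hydroxyphenyl)propanoic acid | O[C@@H](Cc1ccc(O)cc1)C(=O)O | intermediate
3 | resorcinol | Oc1cccc(O)c1 | starting material
4 | prenol | CC(C)=CCO | starting material
5 | 2,4-diprenylresorcinol | CC(C)=CCc1ccc(O)c(CC=C(C)C)c1O | intermediate
6 | trimethylsilyl (S)-2-(trimethylsilyloxy)-3-[4-(trimethylsilyloxy)phenyl]propanoate | C[Si](C)(C)O[C@@H](Cc1ccc(O[Si](C)(C)C)cc1)C(=O)O[Si](C)(C)C | intermediate
7 | (S)-2-(trimethylsilyloxy)-3-[4-(trimethylsilyloxy)phenyl]propanoyl chloride | C[Si](C)(C)O[C@@H](Cc1ccc(O[Si](C)(C)C)cc1)C(=O)Cl | intermediate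
8 | 3-hydroxy-2,4-diprenylphenyl (S)-2-hydroxy-3-(4-hydroxyphenyl)propanoate | CC(C)=CCc1ccc(OC(=O)[C@@H](O)Cc2ccc(O)cc2)c(CC=C(C)C)c1O | intermediate
9 | Lespeflorin C6 | CC(C)=CCc1cc(C(=O)[C@@H](O)Cc2ccc(O)cc2)c(O)c(CC=C(C)C)c1O | target

**Step count**
- Total steps: 6. Compounds 6 and 7 are carried forward crude, so only four products are purified. Compound 2 is also sold, and buying it would make the route 5 steps.
- Longest linear sequence: 5 (steps 1 → 3 → 4 → 5 → 6). Step 2 is the one-step second branch that joins at step 5.

**Three steps most likely to fail**
1. **Step 6 (proposed new step).**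
   - Risks: cage escape back to 5, decarbonylation, photocyclisation of the o-prenylphenol to a chroman, and slow conversion because the product filters the light.
   - Fallback (known chemistry): make the bond by polar chemistry. Run the Step 2 prenylation on commercial 4-bromoresorcinol, where only C2 and C6 are open and activated. Protect the product as its bis-MOM ether and carry out Br–Li exchange (n-BuLi, −78 °C). Add the aryllithium to the Weinreb amide of O,O′-bis-TBS-2, then deprotect globally with HCl/MeOH.
2. **Step 2.**
   - Risks: a mixture of 2,4-, 4,6- and 2,4,6-prenylated products, and chroman formation.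
   - Fallback: fix the regiochemistry by metalation instead of electrophilic substitution. Start from commercial 1,3-bis(methoxymethoxy)benzene and run n-BuLi then CuI/prenyl bromide at C2. Repeat the metalation–prenylation at C4, then remove the MOM groups with HCl/MeOH to give 5 (3 steps).
3. **Step 5 (with the labile intermediates 6 and 7 that feed it).**
   - Risks: premature TMS loss leading to self-acylation or oligomers, partial racemisation through a ketene, bis-acylation, and some O3-acylation. The O3-acyl isomer is not a dead end. Its only open ortho/para position is the same C6, so irradiating it would reach 9 by a para shift.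
   - Fallback: switch to persistent protection and carbodiimide activation. Isolate the O,O′-bis-TBS acid of 2 and couple it with 5 by Steglich esterification (EDC/DMAP). Irradiate the bis-silyl ester and remove TBS last with Et3N·3HF.

The ee of 8 and 9 should be checked by chiral HPLC against material made from DL-tyrosine.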